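**Retrosynthetic overview**

1. Both pyranone rings (O1–C2 and C3–C4 of each coumarin) are closed last, by double Wittig olefination and lactonisation of bis-salicylaldehyde 32.
2. The strategy rests on the benzene ring C4a–C5–C6–C7–C8–C8a of the styryl-bound coumarin, which carries oxygen at C7 and C8a and carbon at C4a and C6. It is built by [4+2] addition of the silyl ynol ether 21 of the core enyne across C3 and C6 of the 4-(methoxymethoxy)-2-pyrone-5-carboxylate 25, then loss of CO2 (new bonds C5–C6 and C7–C8).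
3. Ynol ether 21 comes from core aldehyde 14 by Takai iodo-olefination, Sonogashira coupling, acetylide oxidation and O-silylation.
4. Aldehyde 14 comes from anti-SN2' opening of bridged lactone 7 by an aryl Grignard/copper reagent (sets C2 from C1). Lactone 7 comes from an enantioselective Diels–Alder reaction of isoprene with methacrolein (sets C1), Pinnick oxidation and selenolactonisation/selenoxide elimination.
5. Ring order: cyclohexene (step 1), benzene ring of the styryl-bound coumarin (step 15), both pyranones (step 20); the other benzene ring is bought in 8.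

Key step: step 15

**Conventions and assumption**

- Core locants: C1 = quaternary carbon (methyl and the C1 carbon chain), C2 = aryl-bearing CH, C3=C4(CH3), C5, C6.
- Ar = 5-(1,3-dioxolan-2-yl)-2-methoxy-4-(methoxymethoxy)phenyl. The aldehyde of this ring is carried as a dioxolane rather than a dimethyl acetal, because it must survive many chromatographic steps.
- Assumption: the (S)-configured oxazaborolidinium catalyst is taken to deliver the (S)-aldehyde 3 (formyl C–H···O binding model for 2-substituted acroleins); if the facial sense proves opposite, the (R)-catalyst is used and nothing else changes.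

**Route**

Step 1
Reactants: 1 isoprene; 2 methacrolein
Product: 3 (S)-1,4-dimethylcyclohex-3-ene-1-carbaldehyde
Conditions: (S)-3,3-diphenyl-1-(o-tolyl)tetrahydro-1H,3H-pyrrolo[1,2-c][1,3,2]oxazaborole (10 mol %), Tf2NH (8 mol %), CH2Cl2, −78 °C
Reagents that add atoms: none
Why: Enantioselective Diels–Alder reaction under cationic oxazaborolidine catalysis, in which boron-bound s-trans methacrolein is shielded on one face by a catalyst aryl group so that isoprene adds to the open face and sets C1 as S, the diene methyl group directing the 1,4 ("para") regiochemistry.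

Step 2
Reactants: 3 (S)-1,4-dimethylcyclohex-3-ene-1-carbaldehyde
Product: 4 (S)-1,4-dimethylcyclohex-3-ene-1-carboxylic acid
Conditions: NaClO2, NaH2PO4, 2-methyl-2-butene, t-BuOH/H2O, 0 °C → rt
Reagents that add atoms: sodium chlorite, [Na+].[O-]Cl=O
Why: Pinnick oxidation converts the non-enolisable aldehyde into the acid, with the alkene scavenger protecting the ring olefin from hypochlorous acid.

Step 3
Reactants: 4 (S)-1,4-dimethylcyclohex-3-ene-1-carboxylic acid
Product: 7 (1R,4S)-1,4-dimethyl-2-oxabicyclo[2.2.2]oct-5-en-3-one, via selenide lactone 5 (not isolated), via selenoxide 6 (not isolated)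
Conditions: PhSeCl, Et3N, CH2Cl2, −78 °C → rt; then 30% H2O2, pyridine, 0 °C → rt
Reagents that add atoms: none
Why: Phenylselenolactonisation is an anti addition in which the carboxylate opens the seleniranium ion at the more substituted carbon C4 to give the bridged δ-lactone, and selenoxide syn-elimination can only take the eclipsed hydrogen on C2 because C4 is fully substituted, so the C2=C3 alkene forms and the bridge geometry follows from C1.

Step 4
Reactants: 8 5-bromo-2-hydroxy-4-methoxybenzaldehyde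
Product: 9 5-bromo-4-methoxy-2-(methoxymethoxy)benzaldehyde
Conditions: MOMCl, i-Pr2NEt, CH2Cl2, 0 °C → rt
Reagents that add atoms: chloromethyl methyl ether, COCCl
Why: O-alkylation of the phenol (Williamson-type etherification) masks the future C8a oxygen as an acid-labile MOM ether.

Step 5
Reactants: 9 5-bromo-4-methoxy-2-(methoxymethoxy)benzaldehyde
Product: 10 2-[5-bromo-4-methoxy-2-(methoxymethoxy)phenyl]-1,3-dioxolane
Conditions: TMSOCH2CH2OTMS, TMSOTf (2 mol %), CH2Cl2, −78 → −20 °C; pyridine quench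
Reagents that add atoms: 1,2-bis(trimethylsilyloxy)ethane, C[Si](C)(C)OCCO[Si](C)(C)C
Why: Aprotic silyl-transfer acetalisation converts the aldehyde into the dioxolane at low temperature without exposing the aryl MOM ether to protic acid.

Step 6
Reactants: 10 2-[5-bromo-4-methoxy-2-(methoxymethoxy)phenyl]-1,3-dioxolane; 7 (1R,4S)-1,4-dimethyl-2-oxabicyclo[2.2.2]oct-5-en-3-one
Product: 12 (1S,2R)-2-Ar-1,4-dimethylcyclohex-3-ene-1-carboxylic acid, via arylmagnesium bromide 11 (not isolated)
Conditions: Mg, LiCl, THF, 35 °C; then CuBr·SMe2 (20 mol %), 7, THF/Me2S, −20 → 0 °C; aq. NaH2PO4 (pH 4–5)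
Reagents that add atoms: none
Why: Copper-catalysed anti-SN2' allylic substitution of a bicyclic vinyl lactone, in which the arylcopper species adds to C2 on the face opposite the departing tertiary bridgehead carboxylate (direct SN2 is impossible there), so the aryl group ends up trans to the C1 carboxyl group, C2 is set from C1 and the double bond moves to C3=C4.

Step 7
Reactants: 12 (1S,2R)-2-Ar-1,4-dimethylcyclohex-3-ene-1-carboxylic acid
Product: 13 [(1S,2S)-2-Ar-1,4-dimethylcyclohex-3-en-1-yl]methanol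
Conditions: LiAlH4, THF, 0 → 50 °C
Reagents that add atoms: none
Why: Hydride reduction of the hindered carboxylic acid to the neopentyl-type primary alcohol leaves the acetal, MOM ether and alkene untouched.

Step 8
Reactants: 13 [(1S,2S)-2-Ar-1,4-dimethylcyclohex-3-en-1-yl]methanol
Product: 14 (1S,2R)-2-Ar-1,4-dimethylcyclohex-3-ene-1-carbaldehyde
Conditions: DMP (1,1,1-triacetoxy-1,1-dihydro-1,2-benziodoxol-3(1H)-one), NaHCO3, CH2Cl2, 0 °C → rt
Reagents that add atoms: none
Why: Buffered hypervalent-iodine oxidation gives the aldehyde, which has no α-hydrogen and so cannot epimerise, under conditions mild enough for the acetal.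

Step 9
Reactants: 14 (1S,2R)-2-Ar-1,4-dimethylcyclohex-3-ene-1-carbaldehyde
Product: 15 (1S,2S)-2-Ar-1-[(E)-2-iodoethenyl]-1,4-dimethylcyclohex-3-ene
Conditions: CrCl2, CHI3, THF/dioxane, 0 °C → rt
Reagents that add atoms: iodoform, IC(I)I
Why: Takai olefination, in which the geminal dichromium species from CHI3 and CrCl2 adds to the hindered aldehyde and eliminates to the (E)-vinyl iodide, the large quaternary substituent favouring the E isomer.

Step 10
Reactants: 15 (1S,2S)-2-Ar-1-[(E)-2-iodoethenyl]-1,4-dimethylcyclohex-3-ene; 16 ethynyltrimethylsilane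
Product: 17 (1R,2S)-2-Ar-1,4-dimethyl-1-[(E)-4-(trimethylsilyl)but-1-en-3-yn-1-yl]cyclohex-3-ene
Conditions: Pd(PPh3)2Cl2 (3 mol %), CuI (6 mol %), Et3N, THF, rt
Reagents that add atoms: none
Why: Sonogashira coupling of a vinyl iodide proceeds with retention of the E geometry at room temperature.

Step 11
Reactants: 17 (1R,2S)-2-Ar-1,4-dimethyl-1-[(E)-4-(trimethylsilyl)but-1-en-3-yn-1-yl]cyclohex-3-ene
Product: 18 (1R,2S)-2-Ar-1-[(E)-but-1-en-3-yn-1-yl]-1,4-dimethylcyclohex-3-ene
Conditions: K2CO3, MeOH/THF, rt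
Reagents that add atoms: none
Why: Methanolysis of the alkynyl C–Si bond under mild base frees the terminal alkyne without affecting any other group.

Step 12
Reactants: 18 (1R,2S)-2-Ar-1-[(E)-but-1-en-3-yn-1-yl]-1,4-dimethylcyclohex-3-ene
Product: 21 (1R,2S)-2-Ar-1,4-dimethyl-1-[(E)-4-(triisopropylsilyloxy)but-1-en-3-yn-1-yl]cyclohex-3-ene, via lithium acetylide 19 (not isolated), via lithium ynolate 20 (not isolated)
Conditions: LiHMDS, THF, −78 °C; t-BuOOLi (from t-BuOOH + LiHMDS), −78 → 0 °C; TIPSOTf, −78 → 0 °C; Et3N-deactivated silica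
Reagents that add atoms: tert-butyl hydroperoxide, CC(C)(C)OO; triisopropylsilyl triflate, CC(C)[Si](OS(=O)(=O)C(F)(F)F)(C(C)C)C(C)C
Why: Electrophilic oxygenation of a lithium acetylide by lithium tert-butyl peroxide gives the lithium ynolate, which the bulky silyl triflate traps on oxygen to give the silyl ynol ether.

Step 13
Reactants: 22 diethyl 1,3-acetonedicarboxylate
Product: 24 ethyl 4-hydroxy-6-oxo-6H-pyran-3-carboxylate, via ethoxymethylene diester 23 (not isolated)
Conditions: HC(OEt)3, Ac2O, 130 °C; then 4 M aq. HCl, rt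
Reagents that add atoms: triethyl orthoformate, CCOC(OCC)OCC; water, O
Why: Ethoxymethylenation of the active methylene group followed by acid hydrolysis of the enol ether and lactonisation of the hydroxymethylene oxygen onto the distal ester closes the 4-hydroxy-2-pyrone.

Step 14
Reactants: 24 ethyl 4-hydroxy-6-oxo-6H-pyran-3-carboxylate
Product: 25 ethyl 4-(methoxymethoxy)-6-oxo-6H-pyran-3-carboxylate
Conditions: MOMCl, i-Pr2NEt, CH2Cl2, 0 °C
Reagents that add atoms: chloromethyl methyl ether, COCCl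
Why: The acidic 4-hydroxyl of the pyrone is O-alkylated by the hard chloromethyl ether, placing the MOM group on the future C8a oxygen.

Step 15
Reactants: 21 (1R,2S)-2-Ar-1,4-dimethyl-1-[(E)-4-(triisopropylsilyloxy)but-1-en-3-yn-1-yl]cyclohex-3-ene; 25 ethyl 4-(methoxymethoxy)-6-oxo-6H-pyran-3-carboxylate
Product: 27 ethyl 5-[(E)-2-[(1R,2S)-2-Ar-1,4-dimethylcyclohex-3-en-1-yl]ethenyl]-2-(methoxymethoxy)-4-(triisopropylsilyloxy)benzoate, via bicyclic lactone adduct 26 (not isolated)
Conditions: PhMe, 110 °C, sealed tube, 4 Å MS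
Reagents that add atoms: none
Why: This is an inverse-electron-demand [4+2] cycloaddition in which the nucleophilic alkenyl-bearing carbon of the ynol ether bonds to pyrone C6 (β to the ester, δ to the lactone carbonyl) and the silyloxy-bearing carbon bonds to C3, giving the 2-oxabicyclo[2.2.2]octa-5,7-dien-3-one 26, which expels CO2 by retro-[4+2] to the benzoate. The closest known reaction type is the benzannulation of siloxyalkynes, alkoxyalkynes and ynamines with coumalate-type 2-pyrones. The benzene ring is closed by intermolecular cycloaddition across the diene termini followed by cycloreversion, not by cyclisation of a tether, and the bonds formed are C5–C6 and C7–C8 of the future coumarin. No stereocentre is created, since the two bridgehead centres of 26 vanish on aromatisation and the remote, non-epimerisable centres C1 and C2 are untouched. The step needs regioselectivity, which polarity matching should secure so that alkenyl lands at C6, silyloxy at C7, MOM-oxy at C8a and the ester at C4a. It also needs chemoselectivity, which follows from the conjugated and ring alkenes being far poorer 2π partners than the ynol ether and from neutral, metal-free conditions that spare the acetal and MOM groups and avoid metal-promoted [2+2] pathways.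

Step 16
Reactants: 27 ethyl 5-[(E)-2-[(1R,2S)-2-Ar-1,4-dimethylcyclohex-3-en-1-yl]ethenyl]-2-(methoxymethoxy)-4-(triisopropylsilyloxy)benzoate
Product: 29 ethyl 5-[(E)-2-[(1R,2S)-2-Ar-1,4-dimethylcyclohex-3-en-1-yl]ethenyl]-4-methoxy-2-(methoxymethoxy)benzoate, via tetrabutylammonium phenoxide 28 (not isolated)
Conditions: TBAF, THF, 0 °C; then MeI, rt
Reagents that add atoms: iodomethane, CI
Why: Fluoride cleaves the aryl silyl ether and the resulting ammonium phenoxide is O-methylated in the same flask (Williamson etherification), installing the C7 methoxy group.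

Step 17
Reactants: 29 ethyl 5-[(E)-2-[(1R,2S)-2-Ar-1,4-dimethylcyclohex-3-en-1-yl]ethenyl]-4-methoxy-2-(methoxymethoxy)benzoate
Product: 30 [5-[(E)-2-[(1R,2S)-2-Ar-1,4-dimethylcyclohex-3-en-1-yl]ethenyl]-4-methoxy-2-(methoxymethoxy)phenyl]methanol
Conditions: i-Bu2AlH, CH2Cl2, −78 → 0 °C; Rochelle salt work-up
Reagents that add atoms: none
Why: Hydride reduction of the aryl ester to the benzylic alcohol is reliable at low temperature, where the dioxolane and MOM ethers are inert.

Step 18
Reactants: 30 [5-[(E)-2-[(1R,2S)-2-Ar-1,4-dimethylcyclohex-3-en-1-yl]ethenyl]-4-methoxy-2-(methoxymethoxy)phenyl]methanol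
Product: 31 5-[(E)-2-[(1R,2S)-2-Ar-1,4-dimethylcyclohex-3-en-1-yl]ethenyl]-4-methoxy-2-(methoxymethoxy)benzaldehyde
Conditions: MnO2, CH2Cl2, rt
Reagents that add atoms: none
Why: MnO2 selectively oxidises the electron-rich benzylic alcohol to the aldehyde under neutral conditions.

Step 19
Reactants: 31 5-[(E)-2-[(1R,2S)-2-Ar-1,4-dimethylcyclohex-3-en-1-yl]ethenyl]-4-methoxy-2-(methoxymethoxy)benzaldehyde
Product: 32 5-[(E)-2-[(1R,2S)-2-(5-formyl-4-hydroxy-2-methoxyphenyl)-1,4-dimethylcyclohex-3-en-1-yl]ethenyl]-2-hydroxy-4-methoxybenzaldehyde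
Conditions: 3 M aq. HCl, THF, 40 °C
Reagents that add atoms: water, O
Why: Acid hydrolysis removes the dioxolane and both MOM ethers in one operation, the MOM groups being activated by the ortho formyl groups, so mild acid should suffice and spare the alkenes.

Step 20
Reactants: 32 5-[(E)-2-[(1R,2S)-2-(5-formyl-4-hydroxy-2-methoxyphenyl)-1,4-dimethylcyclohex-3-en-1-yl]ethenyl]-2-hydroxy-4-methoxybenzaldehyde
Product: 34 7-methoxy-6-[(E)-2-[(1R,2S)-2-(7-methoxy-2-oxo-2H-chromen-6-yl)-1,4-dimethylcyclohex-3-en-1-yl]ethenyl]-2H-chromen-2-one, via bis-cinnamate 33 (not isolated)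
Conditions: Ph3P=CHCO2Et, PhNEt2, reflux
Reagents that add atoms: ethyl (triphenylphosphoranylidene)acetate, CCOC(=O)C=P(c1ccccc1)(c1ccccc1)c1ccccc1
Why: Wittig olefination of both formyl groups gives the ortho-hydroxycinnamates, which at the reflux temperature of the aniline solvent equilibrate to the Z form and lactonise with loss of ethanol, closing both pyranone rings without touching a stereocentre.

**Compound list**

1 | isoprene | C=CC(C)=C | starting material
2 | methacrolein | C=C(C)C=O | starting material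
3 | (S)-1,4-dimethylcyclohex-3-ene-1-carbaldehyde | O=C[C@]1(C)CC=C(C)CC1 | intermediate
4 | (S)-1,4-dimethylcyclohex-3-ene-1-carboxylic acid | OC(=O)[C@]1(C)CC=C(C)CC1 | intermediate
5 | (1R,4S,6R)-1,4-dimethyl-6-(phenylselanyl)-2-oxabicyclo[2.2.2]octan-3-one (selenide lactone, Se anti to the ring oxygen) | O=C1O[C@@]2(C)[C@H]([Se]c3ccccc3)C[C@]1(C)CC2 | intermediate
6 | Se-oxide of 5 (selenoxide, mixture at selenium) | O=C1O[C@@]2(C)[C@H]([Se](=O)c3ccccc3)C[C@]1(C)CC2 | intermediate
7 | (1R,4S)-1,4-dimethyl-2-oxabicyclo[2.2.2]oct-5-en-3-one | O=C1O[C@@]2(C)C=C[C@]1(C)CC2 | intermediate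
8 | 5-bromo-2-hydroxy-4-methoxybenzaldehyde | COc1cc(O)c(C=O)cc1Br | starting material
9 | 5-bromo-4-methoxy-2-(methoxymethoxy)benzaldehyde | COCOc1cc(OC)c(Br)cc1C=O | intermediate
10 | 2-[5-bromo-4-methoxy-2-(methoxymethoxy)phenyl]-1,3-dioxolane | COCOc1cc(OC)c(Br)cc1C1OCCO1 | intermediate
11 | [5-(1,3-dioxolan-2-yl)-2-methoxy-4-(methoxymethoxy)phenyl]magnesium bromide | COCOc1cc(OC)c([Mg]Br)cc1C1OCCO1 | intermediate
12 | (1S,2R)-2-Ar-1,4-dimethylcyclohex-3-ene-1-carboxylic acid (Ar trans to CO2H) | OC(=O)[C@@]1(C)CCC(C)=C[C@@H]1c1cc(C2OCCO2)c(OCOC)cc1OC | intermediate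
13 | [(1S,2S)-2-Ar-1,4-dimethylcyclohex-3-en-1-yl]methanol | OC[C@@]1(C)CCC(C)=C[C@@H]1c1cc(C2OCCO2)c(OCOC)cc1OC | intermediate
14 | (1S,2R)-2-Ar-1,4-dimethylcyclohex-3-ene-1-carbaldehyde | O=C[C@@]1(C)CCC(C)=C[C@@H]1c1cc(C2OCCO2)c(OCOC)cc1OC | intermediate
15 | (1S,2S)-2-Ar-1-[(E)-2-iodoethenyl]-1,4-dimethylcyclohex-3-ene | I/C=C/[C@@]1(C)CCC(C)=C[C@@H]1c1cc(C2OCCO2)c(OCOC)cc1OC | intermediate
16 | ethynyltrimethylsilane | C#C[Si](C)(C)C | starting material
17 | (1R,2S)-2-Ar-1,4-dimethyl-1-[(E)-4-(trimethylsilyl)but-1-en-3-yn-1-yl]cyclohex-3-ene | C[Si](C)(C)C#C/C=C/[C@@]1(C)CCC(C)=C[C@@H]1c1cc(C2OCCO2)c(OCOC)cc1OC | intermediate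
18 | (1R,2S)-2-Ar-1-[(E)-but-1-en-3-yn-1-yl]-1,4-dimethylcyclohex-3-ene | C#C/C=C/[C@@]1(C)CCC(C)=C[C@@H]1c1cc(C2OCCO2)c(OCOC)cc1OC | intermediate
19 | lithium acetylide of 18 | [Li]C#C/C=C/[C@@]1(C)CCC(C)=C[C@@H]1c1cc(C2OCCO2)c(OCOC)cc1OC | intermediate
20 | lithium ynolate derived from 19 | [Li]OC#C/C=C/[C@@]1(C)CCC(C)=C[C@@H]1c1cc(C2OCCO2)c(OCOC)cc1OC | intermediate
21 | (1R,2S)-2-Ar-1,4-dimethyl-1-[(E)-4-(triisopropylsilyloxy)but-1-en-3-yn-1-yl]cyclohex-3-ene (silyl ynol ether) | CC(C)[Si](OC#C/C=C/[C@@]1(C)CCC(C)=C[C@@H]1c1cc(C2OCCO2)c(OCOC)cc1OC)(C(C)C)C(C)C | intermediate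
22 | diethyl 1,3-acetonedicarboxylate | CCOC(=O)CC(=O)CC(=O)OCC | starting material
23 | diethyl 2-(ethoxymethylene)-3-oxopentanedioate | CCOC=C(C(=O)OCC)C(=O)CC(=O)OCC | intermediate
24 | ethyl 4-hydroxy-6-oxo-6H-pyran-3-carboxylate | CCOC(=O)C1=COC(=O)C=C1O | intermediate
25 | ethyl 4-(methoxymethoxy)-6-oxo-6H-pyran-3-carboxylate | CCOC(=O)C1=COC(=O)C=C1OCOC | intermediate
26 | 2-oxabicyclo[2.2.2]octa-5,7-dien-3-one adduct of 21 and 25 (bridgeheads unassigned) | O=C1OC2C(C(=O)OCC)=C(OCOC)C1C(O[Si](C(C)C)(C(C)C)C(C)C)=C2/C=C/[C@@]1(C)CCC(C)=C[C@@H]1c1cc(C2OCCO2)c(OCOC)cc1OC | intermediate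
27 | ethyl 5-[(E)-2-[(1R,2S)-2-Ar-1,4-dimethylcyclohex-3-en-1-yl]ethenyl]-2-(methoxymethoxy)-4-(triisopropylsilyloxy)benzoate | CCOC(=O)c1cc(/C=C/[C@@]2(C)CCC(C)=C[C@@H]2c2cc(C3OCCO3)c(OCOC)cc2OC)c(O[Si](C(C)C)(C(C)C)C(C)C)cc1OCOC | intermediate
28 | tetrabutylammonium phenoxide from 27 | CCOC(=O)c1cc(/C=C/[C@@]2(C)CCC(C)=C[C@@H]2c2cc(C3OCCO3)c(OCOC)cc2OC)c([O-])cc1OCOC.CCCC[N+](CCCC)(CCCC)CCCC | intermediate
29 | ethyl 5-[(E)-2-[(1R,2S)-2-Ar-1,4-dimethylcyclohex-3-en-1-yl]ethenyl]-4-methoxy-2-(methoxymethoxy)benzoate | CCOC(=O)c1cc(/C=C/[C@@]2(C)CCC(C)=C[C@@H]2c2cc(C3OCCO3)c(OCOC)cc2OC)c(OC)cc1OCOC | intermediate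
30 | [5-[(E)-2-[(1R,2S)-2-Ar-1,4-dimethylcyclohex-3-en-1-yl]ethenyl]-4-methoxy-2-(methoxymethoxy)phenyl]methanol | OCc1cc(/C=C/[C@@]2(C)CCC(C)=C[C@@H]2c2cc(C3OCCO3)c(OCOC)cc2OC)c(OC)cc1OCOC | intermediate
31 | 5-[(E)-2-[(1R,2S)-2-Ar-1,4-dimethylcyclohex-3-en-1-yl]ethenyl]-4-methoxy-2-(methoxymethoxy)benzaldehyde | O=Cc1cc(/C=C/[C@@]2(C)CCC(C)=C[C@@H]2c2cc(C3OCCO3)c(OCOC)cc2OC)c(OC)cc1OCOC | intermediate
32 | 5-[(E)-2-[(1R,2S)-2-(5-formyl-4-hydroxy-2-methoxyphenyl)-1,4-dimethylcyclohex-3-en-1-yl]ethenyl]-2-hydroxy-4-methoxybenzaldehyde | O=Cc1cc(/C=C/[C@@]2(C)CCC(C)=C[C@@H]2c2cc(C=O)c(O)cc2OC)c(OC)cc1O | intermediate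
33 | bis[ethyl (E)-2-hydroxycinnamate] from 32 | CCOC(=O)/C=C/c1cc(/C=C/[C@@]2(C)CCC(C)=C[C@@H]2c2cc(/C=C/C(=O)OCC)c(O)cc2OC)c(OC)cc1O | intermediate
34 | 7-methoxy-6-[(E)-2-[(1R,2S)-2-(7-methoxy-2-oxo-2H-chromen-6-yl)-1,4-dimethylcyclohex-3-en-1-yl]ethenyl]-2H-chromen-2-one | COc1cc2oc(=O)ccc2cc1/C=C/[C@@]1(C)CCC(C)=C[C@@H]1c1cc2ccc(=O)oc2cc1OC | target

**Step count and risks**

Total step count: 20. Longest linear sequence: 16 steps (1–3, 6–12, 15–20).

Most likely to fail:

1. Step 15 (pyrone benzannulation). The 4-alkoxy donor may make the pyrone too slow a diene, so that the silyl ynol ether rearranges to a silylketene or decomposes before cycloaddition, or some of the reversed regiochemistry may form. A catalytic variant (AgNTf2, 5 mol %, CH2Cl2, rt) would be tried first. The fallback gives up the cycloaddition and attaches a preformed arene to the vinyl iodide. It sets out from bromo aldehyde 9, which under Miyaura borylation (B2pin2, Pd(dppf)Cl2, KOAc, dioxane, 90 °C) should give 4-methoxy-2-(methoxymethoxy)-5-(4,4,5,5-tetramethyl-1,3,2-dioxaborolan-2-yl)benzaldehyde F1. Suzuki–Miyaura coupling of this with vinyl iodide 15 (Pd(PPh3)4, K3PO4, dioxane/H2O, 60 °C) should give aldehyde 31 with retention of the E geometry. The route is rejoined at 31.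

2. Step 6 (anti-SN2' opening). The aryl Grignard reagent may attack the lactone carbonyl, or substitution at the allylic carbon next to the quaternary centre may be too slow, so that reduction or homocoupling takes over. The fallback changes the mechanism to a π-allyl palladium coupling. It sets out from bromide 10, which is borylated (B2pin2, Pd(dppf)Cl2, KOAc, dioxane, 90 °C) to 2-[5-(1,3-dioxolan-2-yl)-2-methoxy-4-(methoxymethoxy)phenyl]-4,4,5,5-tetramethyl-1,3,2-dioxaborolane F2. Lactone 7 is then ionised by zerovalent palladium (Pd2(dba)3, PPh3, K3PO4, THF/H2O, 50 °C) with inversion. Transmetallation and reductive elimination at the less hindered allyl terminus C2 with retention should give the same trans acid. The route is rejoined at 12.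

3. Step 12 (acetylide oxidation and O-silylation). Oxygen transfer to the conjugated enynyl acetylide may be incomplete, silylation may occur at carbon, or the siloxy enyne may be lost on purification. The fallback builds the ynolate by carbon-chain rearrangement instead. It sets out from aldehyde 14, which under Horner–Wadsworth–Emmons olefination (triethyl phosphonoacetate, NaH, THF, 0 °C → rt) should give ethyl (E)-3-[(1R,2S)-2-Ar-1,4-dimethylcyclohex-3-en-1-yl]prop-2-enoate F3. Kowalski-type treatment (LiCHBr2 from CH2Br2 and LiTMP, THF, −78 °C) should convert it into the lithium enolate of the dibromomethyl ketone F4. Bromine–lithium exchange with n-BuLi and warming should induce 1,2-migration of the alkenyl group to lithium ynolate 20, which is trapped with TIPSOTf as in the main route. The route is rejoined at 21.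

**Further compounds**

F1 | step 15 | 4-methoxy-2-(methoxymethoxy)-5-(4,4,5,5-tetramethyl-1,3,2-dioxaborolan-2-yl)benzaldehyde | COCOc1cc(OC)c(B2OC(C)(C)C(C)(C)O2)cc1C=O
F2 | step 6 | 2-[5-(1,3-dioxolan-2-yl)-2-methoxy-4-(methoxymethoxy)phenyl]-4,4,5,5-tetramethyl-1,3,2-dioxaborolane | COCOc1cc(OC)c(B2OC(C)(C)C(C)(C)O2)cc1C1OCCO1
F3 | step 12 | ethyl (E)-3-[(1R,2S)-2-Ar-1,4-dimethylcyclohex-3-en-1-yl]prop-2-enoate | CCOC(=O)/C=C/[C@@]1(C)CCC(C)=C[C@@H]1c1cc(C2OCCO2)c(OCOC)cc1OC
F4 | step 12 | lithium enolate of (E)-1,1-dibromo-4-[(1R,2S)-2-Ar-1,4-dimethylcyclohex-3-en-1-yl]but-3-en-2-one | [Li]OC(=C(Br)Br)/C=C/[C@@]1(C)CCC(C)=C[C@@H]1c1cc(C2OCCO2)c(OCOC)cc1OC
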